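Draw the rate at 20 % conversion as a curve against free catalyst, on logarithmic axes.

| flask | substrate | coupling partner | free catalyst | second catalyst | impurity | remark |
|---|---|---|---|---|---|---|
| alpha | 0.10 M | 1 equiv | 1 mol% | 0.18 mol% | 0.72 mM | run made earlier |
| theta | 0.15 M | 1 equiv | 1 mol% | 0.18 mol% | 0.72 mM | run made earlier |
| zeta | 0.20 M | 1 equiv | 1.5 mol% | 0.18 mol% | 0.72 mM | run made earlier |
| flask | 0.20 M | 1.00 equiv | 1 mol% | 0.18 mol% | 0.72 mM |  |

| run | time / h | product / % | substrate / % |
|---|---|---|---|
| alpha | 0.500 | 0.6 | 95.2 |
| alpha | 1.33 | 2.0 | 92.9 |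
| alpha | 3.00 | 6.0 | 87.6 |
| alpha | 6.00 | 13.7 | 78.1 |
| theta | 0.500 | 2.0 | 94.7 |
| theta | 1.33 | 6.1 | 86.8 |
| theta | 3.00 | 16.9 | 74.4 |
| theta | 6.00 | 33.2 | 56.9 |
| zeta | 0.500 | 4.0 | 86.4 |
| zeta | 1.33 | 17.5 | 70.2 |
| zeta | 3.00 | 41.7 | 45.5 |
| zeta | 6.00 | 66.7 | 20.4 |

(each reading ± 0.5 percentage points)

- factor on the rate of making product when 20 % of the substrate are converted if free catalyst is charged twice over
- factor on the rate when 20 % of the substrate are converted if free catalyst is charged at 10 mol% instead

I assume impurity takes free catalyst one for one, so I count charge minus impurity: 1.28 mM in the flask, 2.28 mM in zeta. Zeta's late substrate decay is 2.99 times theta's, and these active amounts predict 2.92. So substrate loss looks pseudo-first-order, with a constant that scales with active catalyst.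

Zeta matches the flask in substrate, partner and second catalyst. I read two constants there. Intermediate is whatever the two readings leave unaccounted for. Product per hour, divided by intermediate and by the partner fraction, gives the drain.

feed in zeta = 0.267 h⁻¹

drain at full partner = 1.64 h⁻¹

Let t be the time to 20 % conversion, with feed scaled to active catalyst. Then x = drain × t. In the flask:

t = 1.49 h, x = 2.44

I call x the drain count: how many drain times fit into the time to that conversion. With steady feed, the share of converted substrate still standing as intermediate is f = (1 − e^(−x))/x. The rate follows f·b, where b = 1 − 20.0 %(1 − f) is the partner fraction.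

flask: f = 0.374, f·b = 0.328

doubled: x = 0.951, f = 0.645, f·b = 0.599, factor 1.83

10 mol%: x = 0.162, f = 0.923, f·b = 0.909, factor 2.78

At large x, f goes as the inverse of x, so the curve starts with slope one. The doubled charge lands on the knee, with x near one. The log slope is 0.642 up to there and 0.235 beyond. As x falls toward nought, f·b goes to one, so the factor levels at 3.05.

The forecast gives 1.8 and 2.7: “Rate is limited by the second step, so it is far from proportional to catalyst.”

The flask gives 1.83 and 2.88.

    second catalyst ⇌ dormant form (K = 2.40, k = 8.80 × 10⁻⁴ min⁻¹)
    free catalyst + impurity → spent catalyst (k = 48.0 M⁻¹ min⁻¹)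
    coupling partner + second catalyst + intermediate → second catalyst + product (k = 400 M⁻² min⁻¹)
    substrate + free catalyst → free catalyst + intermediate (k = 1.90 M⁻¹ min⁻¹)

The flask reaches 20 % conversion at 1.41 h, sooner than my 1.49 h, so its drain count is 2.31, still above the knee. In theta, partner and second catalyst both scale with substrate, so the drain scales with the square of that ratio. That gives x = 2.25 and intermediate at 7.95 % of the substrate charged. Theta's readings pass through 20 % conversion between 1.33 h and 3.00 h, where intermediate reads 7.10 % and then 8.70 %.

The earlier runs and the new flask come from a simulation with made-up constants, noise included.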